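## Structural features

- Target 19 is a flavone. Benzo ring A (C4a, C5–C8, C8a) is fused along C4a–C8a to the γ-pyranone ring C (O1, C2, C3, C4), and the 4-methoxyphenyl ring B sits on C2.
- It has no stereocentre, no stereogenic axis and no configurable double bond, so no stereocentres need relating and the problem is purely regiochemical.
- Every carbon of rings A and C is substituted: OMe on C3, C5, C6 and C8, OH on C7, and the carbonyl at C4.
- Ring A carries five contiguous oxygens (on C5, C6, C7, C8, C8a) in three states: three methyl ethers, one free phenol flanked by two of them, and the ring oxygen O1. Its only carbon substituent is C4.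
- This is the real difficulty. No ring-A C–H is left to steer a substitution. O-selective chemistry also runs against the target, because the C7 OH is the most acidic and is alkylated first, while the peri C5 OMe is the first to fall to Lewis acids. C3 needs an oxygen of its own.
- The fragile points are the C5 OMe (chelation-assisted cleavage), C2 of the pyranone (attack of hard nucleophiles with ring opening), and the electron-rich ring A, which oxidises readily to quinones once a phenol is free.
- The key step exploits this feature: if O1 is read as a methoxy oxygen, ring A has a local twofold axis through C4a and C7 that exchanges C5 with C8a and C6 with C8. Ring A is therefore a 1,2,4,5-tetramethoxybenzene substituted at its two equivalent C–H positions.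
- The key step breaks this symmetry by turning one of the two equivalent oxygens ortho to C4a into O1.

## Logic of the disconnections

**19 ⇒ 18.** The bond concerned is O–CH2 of an acetal placed on the C7 oxygen. O7 is the one oxygen that must end free. It has to be told apart from the C3 hydroxyl when that is methylated, and it must not quench two organometallic steps. The gain is that every other oxygen can be treated as an inert methyl ether. The forward step must release it with mild protic acid and no Lewis acid, so that the C5 OMe stays.

**18 ⇒ 17 ⇒ 14.** The bonds cut are O–CH3 on the C3 oxygen and then C3–O, which is traded for C3–I. C3 is the carbon that the ring closure functionalises at no extra cost, so the C3 oxygen need not be carried through the closure. The gain is that the three-carbon bridge simplifies to a plain alkyne one step further back. The forward steps must turn C3–I into C3–O without a hard nucleophile reaching C2; this calls for halogen–metal exchange, boron and oxidation, followed by methylation of the only free OH.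

**14 ⇒ 12 (key).** The bonds cut are O1–C2 and C3–I, and a CH3 is restored on O1.
- *In one sentence:* 12 is desymmetrised by a demethylative 6-endo-dig iodocyclisation in which one of its two equivalent ortho methoxy oxygens becomes O1. This sentence does not fit the chalcone or 1,3-diketone routes, which start from a free, regiodefined ortho-hydroxyaryl ketone.
- *Reason for the cut:* it removes ring C and all regiochemical information from ring A at once.
- *Gain:* a bicyclic compound with three kinds of ring-A oxygen becomes an open ketone whose aryl group is symmetric and has only two kinds. No selective demethylation or selective methylation is then needed anywhere.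
- *Demand:* the methyl ether oxygen must attack C2 rather than C3, and chloride must then remove the methyl group. No other site may be iodinated and the acetal must survive.

**12 ⇒ 6 + 9.** The bond cut is C4–C4a, which lies on the symmetry axis. The only aromatic C–H of 6 sits between two methoxy groups, so metalation has a single possible site. The gain is a convergent split into a ring-A half and a C2–C4/ring-B half of similar size. The forward step needs mono-addition of a hindered aryl anion to the acyl carbon of 9, without conjugate addition and without a second addition.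

**9 ⇒ 7.** The bond cut is C3–C4, between the alkyne carbon and the carbonyl carbon. The terminal alkyne C–H of 7 is the natural nucleophile, and this leads straight to a commercial arylacetylene. The acyl donor must stop at the amide stage.

**6 ⇒ 4 ⇒ 1.** The bonds cut are O–CH2 of the acetal and then C7–O. C7 is the second of the two equivalent C–H positions of 1, so the fifth oxygen of ring A can be put in without any regiochemical choice. The starting material is a commercial, highly symmetric arene. The forward steps need monometalation only, and an oxidation that stops at the phenol.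

## Other disconnections considered

**Alternative 1:** This is the first that comes to mind.
- *Cut:* C2=C3, then O1–C2 and C3–O.
- *Forward:* aldol condensation of acetophenone A1 with the ring-B aldehyde gives the 2'-hydroxychalcone A2. Algar–Flynn–Oyamada oxidation, 3-O-methylation and debenzylation follow.
- *Why the chosen plan is preferred:* the key step simplifies nothing in ring A, because A1 already holds the full problem. It has six different substituents and three kinds of oxygen, and would be reached only by regioselective acylation, chelation-controlled demethylation and selective 7-O protection. On mechanistic grounds, the 6'-methoxy group of A2 (the future C5 OMe) twists the enone. It favours attack of the phenolate at the α-carbon of the epoxide or enone, which is 5-exo closure to the aurone skeleton, over the 6-membered closure. It is also the conventional route and fails the first test.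

**Alternative 2:** Ring A is built last.
- *Cut:* C4a–C5 and C8–C8a.
- *Forward:* halogen–metal exchange on bromopyranone A4 and 1,2-addition to dimethyl squarate A3 give cyclobutenone A5. Thermolysis (Moore rearrangement: 4π opening to the vinylketene, then 6π closure) gives hydroquinone A6.
- *Why the chosen plan is preferred:* the oxygens on C6 and C7 both arrive as identical methoxy groups from A3, and the free hydroxyls appear on C5 and C8, the wrong carbons. To free O7 alone, one would need a mixed squarate ester with regiocontrolled addition. The other option is a late selective 7-demethylation in competition with the chelation-assisted loss of the C5 OMe. A4 needs a multistep synthesis of its own, and A6 is prone to oxidation to the quinone. The count is clearly higher.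

**Alternative 3:** C4–C4a is cut with reversed polarity.
- *Forward:* an acyl-anion equivalent of the arylpropynal adds 1,2 to tetramethoxy-1,4-benzoquinone A7 and gives quinol A8. Reductive aromatisation gives hydroxy ynone A9, in which the C7 OH stems from the second quinone carbonyl.
- *Why the chosen plan is preferred:* this uses the same symmetry and is attractive, but it has four drawbacks.
  - The four methoxy-bearing carbons of A7 are vinylogous ester positions, where addition–elimination competes with 1,2-addition.
  - The metalated acyl-anion equivalent is ambident (propargyl/allenyl).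
  - An extra redox step is needed.
  - The phenol of A9 would still have to be masked before the C3 hydroxyl is methylated.

  No step is saved, and the distinction of O1 from the C5 oxygen would still rest on the key step chosen here.

Key step: step 5

Remark: 19 is achiral (no stereocentre, axis or configurable double bond), so the demand for a single enantiomer is met without stereocontrol. Compounds 1 and 7 and all reagents are taken as commercial.

## Steps

Step 1
Reactants: 1 1,2,4,5-tetramethoxybenzene
Product: 4 2,3,5,6-tetramethoxyphenol, via aryllithium 2 (not isolated), via dimethyl arylboronate 3 (not isolated)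
Conditions: n-BuLi (1.05 equiv), TMEDA, THF, 0 °C; B(OMe)3, −78 °C → rt; AcOH, 30% aq. H2O2, 0 °C → rt
Reagents that add atoms: hydrogen peroxide OO (phenol oxygen of 4); n-butyllithium [Li]CCCC (Li of 2 only); trimethyl borate COB(OC)OC (B(OMe)2 of 3 only)
Why: Directed ortho-metalation, borylation and peroxide oxidation of the arylboronate; the two C–H positions of 1 are equivalent and each lies between two methoxy groups, so one equivalent of base can give only 2, and the 1,2-shift from boron to oxygen places the new oxygen on that carbon (future C7).

Step 2
Reactants: 4 2,3,5,6-tetramethoxyphenol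
Product: 6 1,2,4,5-tetramethoxy-3-(methoxymethoxy)benzene, via sodium phenolate 5 (not isolated)
Conditions: NaH, THF/DMF, 0 °C; MOMCl, 0 °C → rt
Reagents that add atoms: chloromethyl methyl ether COCCl; sodium hydride [Na+].[H-] (Na of 5 only)
Why: Williamson-type O-alkylation of a phenolate with an α-chloro ether; the acetal is inert to the alkyllithium, Grignard, peroxide and carbonate conditions ahead and leaves under mild protic acid.

Step 3
Reactants: 7 1-ethynyl-4-methoxybenzene
Product: 9 N-methoxy-3-(4-methoxyphenyl)-N-methylprop-2-ynamide, via lithium acetylide 8 (not isolated)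
Conditions: n-BuLi, THF, −78 °C; ClC(O)N(OMe)Me, −78 → 0 °C
Reagents that add atoms: N-methoxy-N-methylcarbamoyl chloride CON(C)C(=O)Cl; n-butyllithium [Li]CCCC (Li of 8 only)
Why: Acylation of a lithium acetylide with a carbamoyl chloride; the N-methoxy-N-methylamide formed is far less electrophilic than the chloride, so a second addition of 8 is not expected.

Step 4
Reactants: 6 1,2,4,5-tetramethoxy-3-(methoxymethoxy)benzene; 9 N-methoxy-3-(4-methoxyphenyl)-N-methylprop-2-ynamide
Product: 12 3-(4-methoxyphenyl)-1-[2,3,5,6-tetramethoxy-4-(methoxymethoxy)phenyl]prop-2-yn-1-one, via aryllithium 10 (not isolated), via tetrahedral lithium adduct 11 (not isolated)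
Conditions: 6, n-BuLi, THF, 0 °C; 9, −78 → −20 °C; AcOH in THF, −78 °C
Reagents that add atoms: n-butyllithium [Li]CCCC (Li of 10 and 11 only)
Why: Directed ortho-metalation and Weinreb ketone synthesis; the only aromatic C–H of 6 lies between two methoxy groups, and the chelated adduct 11 holds until the cold acidic quench, which excludes over-addition and protonates the liberated amine before it can add to the ynone.

Step 5
Reactants: 12 3-(4-methoxyphenyl)-1-[2,3,5,6-tetramethoxy-4-(methoxymethoxy)phenyl]prop-2-yn-1-one
Product: 14 3-iodo-5,6,8-trimethoxy-7-(methoxymethoxy)-2-(4-methoxyphenyl)-4H-chromen-4-one, via methyloxonium chloride 13 (not isolated)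
Conditions: ICl (1.5 equiv), CH2Cl2, −78 → 0 °C; aq. Na2S2O3
Reagents that add atoms: iodine monochloride ClI
Why: This is the known ICl-induced electrophilic cyclisation of 2-methoxyaryl alkynones to 3-iodochromones. ICl polarises the C2≡C3 bond of 12 into an iodonium/vinyl-cation species whose positive charge rests on C2, the carbon that is benzylic to the p-anisyl ring and β to the carbonyl. A lone pair of one ortho methoxy oxygen attacks C2 anti to iodine in a 6-endo-dig closure that forms O1–C2 and C3–I and gives 13, and chloride then removes the methyl group by SN2 as chloromethane, which makes the closure irreversible. The pyranone is the only ring closed, and the 5-exo-dig mode (attack at C3) would place the cation next to the carbonyl and away from the anisyl group and is therefore disfavoured. No stereocentre is formed. No regioselectivity is required in ring A, because the two ortho methoxy groups exchange by rotation about C4–C4a and either closure gives the same 14 with OMOM on C7 and OMe on C5, C6 and C8. Chemoselectivity rests on the substrate: ring A has no C–H to iodinate, ring B is deactivated by conjugation with the ynone and then the pyranone, and low temperature with a small excess of ICl spares the acetal.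

Step 6
Reactants: 14 3-iodo-5,6,8-trimethoxy-7-(methoxymethoxy)-2-(4-methoxyphenyl)-4H-chromen-4-one
Product: 17 3-hydroxy-5,6,8-trimethoxy-7-(methoxymethoxy)-2-(4-methoxyphenyl)-4H-chromen-4-one, via 3-magnesiated flavone 15 (not isolated), via flavon-3-ylboronate 16 (not isolated)
Conditions: i-PrMgCl·LiCl (1.1 equiv), THF, −40 °C; B(OMe)3, −40 → 0 °C; AcOH, 30% aq. H2O2, 0 °C → rt
Reagents that add atoms: hydrogen peroxide OO (C3 oxygen of 17); isopropylmagnesium chloride CC(C)[Mg]Cl (MgCl of 15 only); trimethyl borate COB(OC)OC (B(OMe)2 of 16 only)
Why: Iodine–magnesium exchange on an electron-poor alkenyl iodide is fast at low temperature, where the vinylogous-ester carbonyl at C4 is not attacked; borate trapping and peroxide oxidation of a C3-metalated flavone is the established way to flavonols, and the weakly acidic medium avoids opening of ring C.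

Step 7
Reactants: 17 3-hydroxy-5,6,8-trimethoxy-7-(methoxymethoxy)-2-(4-methoxyphenyl)-4H-chromen-4-one
Product: 18 3,5,6,8-tetramethoxy-7-(methoxymethoxy)-2-(4-methoxyphenyl)-4H-chromen-4-one
Conditions: MeI, K2CO3, acetone, reflux
Reagents that add atoms: iodomethane CI
Why: Williamson O-methylation of the only free hydroxyl; O7 is masked, so no selectivity is required, and carbonate is too weak a nucleophile to open ring C.

Step 8
Reactants: 18 3,5,6,8-tetramethoxy-7-(methoxymethoxy)-2-(4-methoxyphenyl)-4H-chromen-4-one
Product: 19 7-hydroxy-3,5,6,8-tetramethoxy-2-(4-methoxyphenyl)-4H-chromen-4-one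
Conditions: HCl (3 M aq., catalytic amount), MeOH, 50 °C
Reagents that add atoms: none
Why: Acid-catalysed transacetalisation of the MOM ether to methanol; aryl methyl ethers, including the peri C5 OMe, need Lewis acids or strong nucleophiles and are not touched by dilute protic acid.

## Compound list

1 | 1,2,4,5-tetramethoxybenzene | COc1cc(OC)c(OC)cc1OC | starting material
2 | (2,3,5,6-tetramethoxyphenyl)lithium | [Li]c1c(OC)c(OC)cc(OC)c1OC | intermediate (not isolated)
3 | dimethyl (2,3,5,6-tetramethoxyphenyl)boronate | COB(OC)c1c(OC)c(OC)cc(OC)c1OC | intermediate (not isolated)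
4 | 2,3,5,6-tetramethoxyphenol | Oc1c(OC)c(OC)cc(OC)c1OC | intermediate
5 | sodium 2,3,5,6-tetramethoxyphenolate | [Na+].[O-]c1c(OC)c(OC)cc(OC)c1OC | intermediate (not isolated)
6 | 1,2,4,5-tetramethoxy-3-(methoxymethoxy)benzene | COCOc1c(OC)c(OC)cc(OC)c1OC | intermediate
7 | 1-ethynyl-4-methoxybenzene | C#Cc1ccc(OC)cc1 | starting material
8 | lithium (4-methoxyphenyl)acetylide | [Li]C#Cc1ccc(OC)cc1 | intermediate (not isolated)
9 | N-methoxy-3-(4-methoxyphenyl)-N-methylprop-2-ynamide | CON(C)C(=O)C#Cc1ccc(OC)cc1 | intermediate
10 | [2,3,5,6-tetramethoxy-4-(methoxymethoxy)phenyl]lithium | [Li]c1c(OC)c(OC)c(OCOC)c(OC)c1OC | intermediate (not isolated)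
11 | lithium alkoxide of the tetrahedral adduct of 10 and 9 (racemic, transient) | [Li]OC(C#Cc1ccc(OC)cc1)(N(C)OC)c1c(OC)c(OC)c(OCOC)c(OC)c1OC | intermediate (not isolated)
12 | 3-(4-methoxyphenyl)-1-[2,3,5,6-tetramethoxy-4-(methoxymethoxy)phenyl]prop-2-yn-1-one | COCOc1c(OC)c(OC)c(C(=O)C#Cc2ccc(OC)cc2)c(OC)c1OC | intermediate
13 | 3-iodo-1-methyl-4-oxo-4H-chromen-1-ium chloride bearing 5,6,8-OMe, 7-OMOM and 2-(4-methoxyphenyl) | C[O+]1C(c2ccc(OC)cc2)=C(I)C(=O)c2c(OC)c(OC)c(OCOC)c(OC)c21.[Cl-] | intermediate (not isolated)
14 | 3-iodo-5,6,8-trimethoxy-7-(methoxymethoxy)-2-(4-methoxyphenyl)-4H-chromen-4-one | COCOc1c(OC)c(OC)c2c(=O)c(I)c(-c3ccc(OC)cc3)oc2c1OC | intermediate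
15 | [5,6,8-trimethoxy-7-(methoxymethoxy)-2-(4-methoxyphenyl)-4-oxo-4H-chromen-3-yl]magnesium chloride | COCOc1c(OC)c(OC)c2c(=O)c([Mg]Cl)c(-c3ccc(OC)cc3)oc2c1OC | intermediate (not isolated)
16 | dimethyl [5,6,8-trimethoxy-7-(methoxymethoxy)-2-(4-methoxyphenyl)-4-oxo-4H-chromen-3-yl]boronate | COCOc1c(OC)c(OC)c2c(=O)c(B(OC)OC)c(-c3ccc(OC)cc3)oc2c1OC | intermediate (not isolated)
17 | 3-hydroxy-5,6,8-trimethoxy-7-(methoxymethoxy)-2-(4-methoxyphenyl)-4H-chromen-4-one | COCOc1c(OC)c(OC)c2c(=O)c(O)c(-c3ccc(OC)cc3)oc2c1OC | intermediate
18 | 3,5,6,8-tetramethoxy-7-(methoxymethoxy)-2-(4-methoxyphenyl)-4H-chromen-4-one | COCOc1c(OC)c(OC)c2c(=O)c(OC)c(-c3ccc(OC)cc3)oc2c1OC | intermediate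
19 | 7-hydroxy-3,5,6,8-tetramethoxy-2-(4-methoxyphenyl)-4H-chromen-4-one | COc1ccc(-c2oc3c(OC)c(O)c(OC)c(OC)c3c(=O)c2OC)cc1 | target

## Step count and least certain steps

Total step count: 8. Longest linear sequence: 7 (steps 1, 2, 4, 5, 6, 7, 8); step 3 is a one-step branch.

**Step 5 (key step).**
- *What may go wrong:* the two ortho substituents twist the aryl ring out of the carbonyl plane, so the methoxy oxygen may reach C2 slowly. Plain addition of I–Cl across the triple bond could then compete. Loss of the acetal to adventitious acid and late iodination of ring B by excess reagent are lesser concerns.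
- *Fallback (from 12, back at 17):*
  - The closure is separated from the demethylation. BCl3 in CH2Cl2 at low temperature removes one carbonyl-chelated ortho methyl group, and also the acetal, to give 1-(2,4-dihydroxy-3,5,6-trimethoxyphenyl)-3-(4-methoxyphenyl)prop-2-yn-1-one F1. The symmetry again makes the choice of methyl group irrelevant.
  - Acid-promoted (TfOH) 6-endo oxa-Michael closure gives 7-hydroxy-5,6,8-trimethoxy-2-(4-methoxyphenyl)-4H-chromen-4-one F2.
  - Its single hydroxyl is masked again with MOMCl to give 5,6,8-trimethoxy-7-(methoxymethoxy)-2-(4-methoxyphenyl)-4H-chromen-4-one F3.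
  - Deprotonation at C3 with LDA gives the 3-lithioflavone F4. This is trapped with B(OMe)3 as 16 and oxidised with H2O2/AcOH to 17.

**Step 6.**
- *What may go wrong:* protonation of the magnesiated species (net loss of iodine), protodeboronation of the α-boryl enone before oxidation, or addition of the Grignard reagent at C2.
- *Fallback (from 14, back at 18):* the metalation is replaced by an Ullmann-type C–O cross-coupling with methanol (CuI, 1,10-phenanthroline, Cs2CO3, MeOH/toluene, 100 °C). This installs the C3 OMe directly and also saves step 7. The fallback makes no new compound (F0).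

**Step 4.**
- *What may go wrong:* the hindered and basic aryllithium may attack the N-methoxy group (elimination with loss of formaldehyde) or add in conjugate fashion. The liberated amine may also add to the ynone during work-up.
- *Fallback (from 6, back at 12):* the acyl transfer is replaced by carbonyl addition and oxidation. Aryllithium 10 is quenched with DMF to give 2,3,5,6-tetramethoxy-4-(methoxymethoxy)benzaldehyde F5. Acetylide 8 adds to give racemic 3-(4-methoxyphenyl)-1-[2,3,5,6-tetramethoxy-4-(methoxymethoxy)phenyl]prop-2-yn-1-ol F6. MnO2 in CH2Cl2 then oxidises this doubly activated carbinol to 12.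

**Step 1.**
- *What may go wrong:* partial double lithiation, and above all over-oxidation of the very electron-rich para-unsubstituted phenol by excess peroxide.
- *Fallback (from 1, back at 4):* the phenol stays masked while oxidant is present. Aryllithium 2 is quenched with DMF to give 2,3,5,6-tetramethoxybenzaldehyde F7. Baeyer–Villiger oxidation with mCPBA gives 2,3,5,6-tetramethoxyphenyl formate F8. Methanolysis (K2CO3, MeOH) under inert gas, after removal of the oxidant, then releases 4.

## Further compounds

F1 | step 5 | 1-(2,4-dihydroxy-3,5,6-trimethoxyphenyl)-3-(4-methoxyphenyl)prop-2-yn-1-one | COc1ccc(cc1)C#CC(=O)c1c(O)c(OC)c(O)c(OC)c1OC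
F2 | step 5 | 7-hydroxy-5,6,8-trimethoxy-2-(4-methoxyphenyl)-4H-chromen-4-one | COc1ccc(cc1)-c1cc(=O)c2c(OC)c(OC)c(O)c(OC)c2o1
F3 | step 5 | 5,6,8-trimethoxy-7-(methoxymethoxy)-2-(4-methoxyphenyl)-4H-chromen-4-one | COCOc1c(OC)c(OC)c2c(=O)cc(-c3ccc(OC)cc3)oc2c1OC
F4 | step 5 | [5,6,8-trimethoxy-7-(methoxymethoxy)-2-(4-methoxyphenyl)-4-oxo-4H-chromen-3-yl]lithium | COCOc1c(OC)c(OC)c2c(=O)c([Li])c(-c3ccc(OC)cc3)oc2c1OC
F0 | step 6 | none | none
F5 | step 4 | 2,3,5,6-tetramethoxy-4-(methoxymethoxy)benzaldehyde | COCOc1c(OC)c(OC)c(C=O)c(OC)c1OC
F6 | step 4 | 3-(4-methoxyphenyl)-1-[2,3,5,6-tetramethoxy-4-(methoxymethoxy)phenyl]prop-2-yn-1-ol (racemic) | COCOc1c(OC)c(OC)c(C(O)C#Cc2ccc(OC)cc2)c(OC)c1OC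
F7 | step 1 | 2,3,5,6-tetramethoxybenzaldehyde | COc1cc(OC)c(OC)c(C=O)c1OC
F8 | step 1 | 2,3,5,6-tetramethoxyphenyl formate | COc1cc(OC)c(OC)c(OC=O)c1OC
A1 | alternative 1 | 1-[4-(benzyloxy)-2-hydroxy-3,5,6-trimethoxyphenyl]ethan-1-one | CC(=O)c1c(O)c(OC)c(OCc2ccccc2)c(OC)c1OC
A2 | alternative 1 | (E)-1-[4-(benzyloxy)-2-hydroxy-3,5,6-trimethoxyphenyl]-3-(4-methoxyphenyl)prop-2-en-1-one | COc1ccc(/C=C/C(=O)c2c(O)c(OC)c(OCc3ccccc3)c(OC)c2OC)cc1
A3 | alternative 2 | dimethyl squarate (3,4-dimethoxycyclobut-3-ene-1,2-dione) | COC1=C(OC)C(=O)C1=O
A4 | alternative 2 | 5-bromo-3-methoxy-2-(4-methoxyphenyl)-4H-pyran-4-one | COc1ccc(cc1)C1=C(OC)C(=O)C(Br)=CO1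
A5 | alternative 2 | 4-hydroxy-2,3-dimethoxy-4-[5-methoxy-6-(4-methoxyphenyl)-4-oxo-4H-pyran-3-yl]cyclobut-2-en-1-one (racemic) | COc1ccc(cc1)C1=C(OC)C(=O)C(=CO1)C1(O)C(OC)=C(OC)C1=O
A6 | alternative 2 | 5,8-dihydroxy-3,6,7-trimethoxy-2-(4-methoxyphenyl)-4H-chromen-4-one | COc1ccc(cc1)-c1oc2c(O)c(OC)c(OC)c(O)c2c(=O)c1OC
A7 | alternative 3 | 2,3,5,6-tetramethoxycyclohexa-2,5-diene-1,4-dione | COC1=C(OC)C(=O)C(OC)=C(OC)C1=O
A8 | alternative 3 | 4-hydroxy-2,3,5,6-tetramethoxy-4-[3-(4-methoxyphenyl)prop-2-ynoyl]cyclohexa-2,5-dien-1-one | COC1=C(OC)C(O)(C(=O)C#Cc2ccc(OC)cc2)C(OC)=C(OC)C1=O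
A9 | alternative 3 | 1-(4-hydroxy-2,3,5,6-tetramethoxyphenyl)-3-(4-methoxyphenyl)prop-2-yn-1-one | COc1ccc(cc1)C#CC(=O)c1c(OC)c(OC)c(O)c(OC)c1OC
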